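**Strategy**

Ring A (C1 gem-dimethyl carbon, C2, C3 carbonyl, C4 vinyl CH, C5 methyl-bearing carbon, C6 stereocenter) is made from an acyclic aldehyde in which C4 and the C5 methyl are the two ends of an isopropenyl group on C6. A Me2AlCl-promoted carbonyl-ene cyclization joins the aldehyde carbon C3 to the terminal methylene C4 and closes the six-membered ring in one operation; oxidation and double-bond shift then give the enone. The precursor, (4S)-4-(2-silyloxyethyl)-3,3,5-trimethylhex-5-enal, comes from an anionic oxy-Cope shift that sets C6 and the quaternary C1 together. The ring A iodide, a C14 bromobutenolide trienal and a C15 epoxy phosphonium salt are united by Negishi coupling and Wittig olefination.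

Key step: step 5

Numbering: carotenoid numbering is used (ring A C1–C6; chain C7, C8; butenolide C9–C11 with lactone carbonyl C19; polyene C12–C15 and C15'–C7'; epoxide ring C1'–C6').

Assumption: (4R,6R)-actinol 23, dialdehyde 17 and phosphonate 29 are bought as commercial carotenoid building blocks, and (S)-TRIP is taken to show with prenal the facial sense known for its propargylborations of aryl aldehydes.

**Route**

Step 1
Reactants: 1 3-methylbut-2-enal (prenal); 2 allenylboronic acid pinacol ester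
Product: 4 (4S)-6-methylhept-5-en-1-yn-4-ol, via borate ester 3 (not isolated)
Conditions: (S)-TRIP (5 mol %), 4 Å MS, toluene, −20 °C → rt; aq. NaHCO3 work-up
Reagents that add atoms: none
Why: Chiral phosphoric acid catalysed propargylboration, in which the allenyl group is delivered SE2' through a closed six-membered transition state to the Si face of the aldehyde and sets the (4S) carbinol.

Step 2
Reactants: 4 (4S)-6-methylhept-5-en-1-yn-4-ol
Product: 6 (3E,6S)-4,8-dimethylnona-3,7-diene-1,6-diol, via alkenylalane 5 (not isolated)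
Conditions: Me3Al (3 equiv), Cp2ZrCl2 (0.3 equiv), CH2Cl2, 0 °C → rt; volatiles removed; n-BuLi, THF/hexane, −78 → 0 °C; ethylene oxide, 0 °C → rt; aq. KNaC4H4O6
Reagents that add atoms: trimethylaluminium C[Al](C)C; ethylene oxide C1CO1
Why: Zirconium-catalysed Negishi carboalumination adds methyl and aluminium syn across the terminal alkyne with aluminium at the terminus, which fixes the (E)-trisubstituted alkene, and the derived lithium alanate opens ethylene oxide with retention of that geometry.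

Step 3
Reactants: 6 (3E,6S)-4,8-dimethylnona-3,7-diene-1,6-diol
Product: 7 (4S,6E)-9-(tert-butyldimethylsilyloxy)-2,6-dimethylnona-2,6-dien-4-ol
Conditions: TBSCl (1.05 equiv), imidazole, CH2Cl2, −10 °C
Reagents that add atoms: tert-butyldimethylsilyl chloride CC(C)(C)[Si](C)(C)Cl
Why: Selective silyl ether formation, the primary hydroxyl reacting much faster than the hindered secondary allylic one.

Step 4
Reactants: 7 (4S,6E)-9-(tert-butyldimethylsilyloxy)-2,6-dimethylnona-2,6-dien-4-ol
Product: 9 (4S)-4-[2-(tert-butyldimethylsilyloxy)ethyl]-3,3,5-trimethylhex-5-enal, via potassium enolate 8 (not isolated)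
Conditions: KH (1.5 equiv), 18-crown-6 (1.5 equiv), THF, 0 °C → rt; H2O, −78 °C
Reagents that add atoms: none
Why: Anionic oxy-Cope [3,3] rearrangement through a chair transition state with the alkoxide equatorial (the axial site is blocked by the cis methyl of the prenyl terminus) and the (E)-alkene substituent equatorial, so the carbinol configuration is transferred to C6 while the quaternary C1 and the isopropenyl group form at the same time.

Step 5
Reactants: 9 (4S)-4-[2-(tert-butyldimethylsilyloxy)ethyl]-3,3,5-trimethylhex-5-enal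
Product: 11 (4R)-4-[2-(tert-butyldimethylsilyloxy)ethyl]-5,5-dimethyl-3-methylidenecyclohexan-1-ol (both C1 epimers), via aluminium alkoxide 10 (not isolated)
Conditions: Me2AlCl (1.5 equiv, hexanes), CH2Cl2, −78 → −20 °C; 1 M HCl, 0 °C
Reagents that add atoms: none
Why: Me2AlCl binds the aldehyde oxygen and the activated carbonyl carbon C3 is attacked by the terminal methylene C4 of the isopropenyl group while a hydrogen of the C5 methyl passes to oxygen through a chair-like transition state, i.e. a type 2 intramolecular carbonyl-ene reaction whose closest known class is the Me2AlCl-promoted cyclization of 5-methylhex-5-enals to 3-methylidenecyclohexanols. The six-membered ring closes exo with respect to the C=O and endo with respect to the C4=C5 alkene (the 6-(3,4) ene mode), helped by the gem-dimethyl group at C1. The only new stereocenter is the carbinol C3, which is set without control and is erased by the oxidation in step 6. C6 is not touched because the aluminium alkoxide loses methane, so neither a free carbocation nor a Brønsted acid is present. The selectivity needed is hydrogen transfer from the C5 methyl and not from C6–H, which would give the tetrasubstituted C5=C6 alkene and destroy the stereocenter; the methyl hydrogens can reach the oxygen in the concerted transition state whereas the ring hydrogen at C6 cannot, and the low temperature suppresses chloride capture.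

Step 6
Reactants: 11 (4R)-4-[2-(tert-butyldimethylsilyloxy)ethyl]-5,5-dimethyl-3-methylidenecyclohexan-1-ol
Product: 13 (4R)-4-(2-hydroxyethyl)-3,5,5-trimethylcyclohex-2-en-1-one, via methylidene ketone 12 (not isolated)
Conditions: a) nPr4N[RuO4] (5 mol %), NMO (1.5 equiv), 4 Å MS, CH2Cl2, rt; b) 1 M HCl, MeOH, rt
Reagents that add atoms: none
Why: Ley–Griffith oxidation gives the β,γ-unsaturated ketone, whose exocyclic alkene moves into conjugation by acid-catalysed dienol formation and protonation at the methylene carbon while the same acid cleaves the primary silyl ether; C6 is not enolised under these conditions and keeps its configuration.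

Step 7
Reactants: 13 (4R)-4-(2-hydroxyethyl)-3,5,5-trimethylcyclohex-2-en-1-one
Product: 14 (4R)-4-(2-iodoethyl)-3,5,5-trimethylcyclohex-2-en-1-one
Conditions: I2, PPh3, imidazole, CH2Cl2, 0 °C → rt, dark
Reagents that add atoms: iodine II
Why: Appel-type iodination, an SN2 displacement of the alkoxyphosphonium ion at the primary carbon that leaves the enone untouched.

Step 8
Reactants: 15 propiolic acid
Product: 16 (2E)-2,3-dibromoprop-2-enoic acid
Conditions: Br2 (1.0 equiv), CHCl3, 0 °C → rt, dark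
Reagents that add atoms: bromine BrBr
Why: Electrophilic anti addition of bromine to the alkyne should give the (E)-dibromide, which places the β-bromine cis to the carboxyl group.

Step 9
Reactants: 17 (2E,4E,6E)-2,7-dimethylocta-2,4,6-trienedial
Product: 18 (2E,4E,6E)-2,7-dimethylnona-2,4,6-trien-8-ynal
Conditions: Me3SiCHN2, LiN(iPr)2, THF, −78 °C; added to 17 (2 equiv), −78 °C → rt
Reagents that add atoms: trimethylsilyldiazomethane C[Si](C)(C)C=[N+]=[N-]
Why: Colvin homologation, in which lithiated trimethylsilyldiazomethane adds to one aldehyde group, Peterson elimination and loss of N2 give an alkylidene carbene and a 1,2-hydrogen shift gives the terminal alkyne, the excess of dialdehyde limiting double reaction.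

Step 10
Reactants: 18 (2E,4E,6E)-2,7-dimethylnona-2,4,6-trien-8-ynal; 16 (2E)-2,3-dibromoprop-2-enoic acid
Product: 20 (2E,4E,6E,8Z)-8-(4-bromo-5-oxofuran-2(5H)-ylidene)-2,7-dimethylocta-2,4,6-trienal, via bromoenynoic acid 19 (not isolated)
Conditions: PdCl2(PPh3)2 (5 mol %), CuI (10 mol %), Et3N (4 equiv), MeCN, rt, dark
Reagents that add atoms: none
Why: Tandem Sonogashira coupling at the more reactive β-bromide (cis to the carboxyl group) followed by 5-exo-dig anti addition of the carboxylate across the alkyne, which should give the (Z)-ylidenebutenolide and keep the α-bromide for the next coupling.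

Step 11
Reactants: 14 (4R)-4-(2-iodoethyl)-3,5,5-trimethylcyclohex-2-en-1-one; 20 (2E,4E,6E,8Z)-8-(4-bromo-5-oxofuran-2(5H)-ylidene)-2,7-dimethylocta-2,4,6-trienal
Product: 22 (2E,4E,6E,8Z)-2,7-dimethyl-8-[5-oxo-4-{2-[(1R)-2,6,6-trimethyl-4-oxocyclohex-2-en-1-yl]ethyl}furan-2(5H)-ylidene]octa-2,4,6-trienal, via alkylzinc iodide 21 (not isolated)
Conditions: a) Zn dust (activated by BrCH2CH2Br and Me3SiCl), LiCl, THF, 40 °C; b) 20, PdCl2(dppf) (5 mol %), THF/NMP, rt, dark
Reagents that add atoms: none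
Why: Direct zinc insertion into the primary iodide gives a functional-group-tolerant alkylzinc reagent that undergoes Negishi sp3–sp2 coupling at the α-bromide of the butenolide, the aldehyde and the enone not being attacked by the organozinc.

Step 12
Reactants: 23 (4R,6R)-4-hydroxy-2,2,6-trimethylcyclohexan-1-one (actinol)
Product: 24 (1R,5R)-3,3,5-trimethyl-4-oxocyclohexyl pivalate
Conditions: PivCl, pyridine, DMAP (cat.), CH2Cl2, 0 °C → rt
Reagents that add atoms: pivaloyl chloride CC(C)(C)C(Cl)=O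
Why: Acylation of the secondary alcohol to a pivalate that survives the enolate, coupling and olefination steps and is removed by the later hydride reduction.

Step 13
Reactants: 24 (1R,5R)-3,3,5-trimethyl-4-oxocyclohexyl pivalate
Product: 25 (1R)-3,5,5-trimethyl-4-(trifluoromethanesulfonyloxy)cyclohex-3-en-1-yl pivalate
Conditions: LiN(iPr)2, THF, −78 °C; PhNTf2, −78 °C → rt
Reagents that add atoms: N-phenylbis(trifluoromethanesulfonimide) O=S(=O)(N(c1ccccc1)S(=O)(=O)C(F)(F)F)C(F)(F)F
Why: The ketone can enolise only towards the methyl-bearing carbon (the other α-carbon is quaternary) and the lithium enolate is trapped on oxygen as the enol triflate, the carbinol stereocenter being untouched.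

Step 14
Reactants: 25 (1R)-3,5,5-trimethyl-4-(trifluoromethanesulfonyloxy)cyclohex-3-en-1-yl pivalate
Product: 26 (1R)-4-(hydroxymethyl)-3,5,5-trimethylcyclohex-3-en-1-yl pivalate
Conditions: Bu3SnCH2OH (1.5 equiv), Pd(PPh3)4 (10 mol %), LiCl (3 equiv), 1,4-dioxane, 100 °C
Reagents that add atoms: (tributylstannyl)methanol CCCC[Sn](CCCC)(CCCC)CO
Why: Stille coupling of the vinyl triflate with the hydroxymethyl stannane, LiCl assisting oxidative addition and transmetalation.

Step 15
Reactants: 26 (1R)-4-(hydroxymethyl)-3,5,5-trimethylcyclohex-3-en-1-yl pivalate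
Product: 27 (1R,4S,6R)-1-(hydroxymethyl)-2,2,6-trimethyl-7-oxabicyclo[4.1.0]heptan-4-yl pivalate
Conditions: Ti(OiPr)4 (0.2 equiv), D-(−)-diethyl tartrate (0.25 equiv), tBuOOH (2 equiv), 4 Å MS, CH2Cl2, −20 °C
Reagents that add atoms: tert-butyl hydroperoxide CC(C)(C)OO
Why: Sharpless asymmetric epoxidation, in which the titanium D-(−)-tartrate complex delivers oxygen to the face of the allylic alcohol anti to the pivalate (the sense that turns (E)-allylic alcohols into (2R,3R)-epoxy alcohols) and so sets the (5'R,6'S) epoxide.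

Step 16
Reactants: 27 (1R,4S,6R)-1-(hydroxymethyl)-2,2,6-trimethyl-7-oxabicyclo[4.1.0]heptan-4-yl pivalate
Product: 28 (1S,4S,6R)-1-formyl-2,2,6-trimethyl-7-oxabicyclo[4.1.0]heptan-4-yl pivalate
Conditions: nPr4N[RuO4] (5 mol %), NMO (1.5 equiv), 4 Å MS, CH2Cl2, rt
Reagents that add atoms: none
Why: Ley–Griffith oxidation of the primary epoxy alcohol to the aldehyde under neutral conditions that spare the epoxide.

Step 17
Reactants: 28 (1S,4S,6R)-1-formyl-2,2,6-trimethyl-7-oxabicyclo[4.1.0]heptan-4-yl pivalate; 29 ethyl (2E)-4-(diethoxyphosphoryl)-3-methylbut-2-enoate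
Product: 30 ethyl (2E,4E)-3-methyl-5-[(1S,4S,6R)-2,2,6-trimethyl-4-(pivaloyloxy)-7-oxabicyclo[4.1.0]heptan-1-yl]penta-2,4-dienoate
Conditions: LiN(SiMe3)2, THF, −78 → 0 °C; then 28, −78 °C → rt
Reagents that add atoms: none
Why: Horner–Wadsworth–Emmons olefination with the vinylogous phosphonate anion, which reacts at the carbon next to phosphorus and should give the (E)-alkene at C7'=C8'.

Step 18
Reactants: 30 ethyl (2E,4E)-3-methyl-5-[(1S,4S,6R)-2,2,6-trimethyl-4-(pivaloyloxy)-7-oxabicyclo[4.1.0]heptan-1-yl]penta-2,4-dienoate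
Product: 31 (1S,4S,6R)-1-[(1E,3E)-5-hydroxy-3-methylpenta-1,3-dien-1-yl]-2,2,6-trimethyl-7-oxabicyclo[4.1.0]heptan-4-ol
Conditions: iBu2AlH (6 equiv), CH2Cl2, −78 → −20 °C; aq. KNaC4H4O6
Reagents that add atoms: none
Why: Hydride reduction of the dienoate to the allylic alcohol and reductive cleavage of the pivalate in one operation, at a temperature where the vinyl epoxide is not opened.

Step 19
Reactants: 31 (1S,4S,6R)-1-[(1E,3E)-5-hydroxy-3-methylpenta-1,3-dien-1-yl]-2,2,6-trimethyl-7-oxabicyclo[4.1.0]heptan-4-ol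
Product: 32 {(2E,4E)-5-[(1S,4S,6R)-4-hydroxy-2,2,6-trimethyl-7-oxabicyclo[4.1.0]heptan-1-yl]-3-methylpenta-2,4-dien-1-yl}triphenylphosphonium bromide
Conditions: Ph3P·HBr (1.05 equiv), MeOH, 0 °C → rt, dark
Reagents that add atoms: triphenylphosphine hydrobromide [Br-].c1ccc(cc1)[PH+](c1ccccc1)c1ccccc1
Why: Phosphonium salt formation, the dienylic primary alcohol being ionised by HBr and captured by triphenylphosphine while the non-allylic secondary alcohol is inert.

Step 20
Reactants: 32 the C15 epoxy phosphonium bromide; 22 the C25 aldehyde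
Product: 35 (5Z)-5-{(2E,4E,6E,8E,10E,12E)-13-[(1S,4S,6R)-4-hydroxy-2,2,6-trimethyl-7-oxabicyclo[4.1.0]heptan-1-yl]-2,7,11-trimethyltrideca-2,4,6,8,10,12-hexaen-1-ylidene}-3-{2-[(1R)-2,6,6-trimethyl-4-oxocyclohex-2-en-1-yl]ethyl}furan-2(5H)-one, via phosphorus ylide 33 (not isolated), via 11'-cis isomer 34 (not isolated)
Conditions: NaN(SiMe3)2 (1.05 equiv), THF, −78 °C; 22, −78 → 0 °C; then benzene, rt, diffuse light until the 11'-cis isomer has equilibrated
Reagents that add atoms: none
Why: Wittig olefination of the polyenal with the semi-stabilised allylic ylide forms C11'=C12' as an E/Z mixture, and the hindered 11'-cis isomer should relax to the all-E polyene; the aldehyde reacts far faster than the ring ketone or the lactone.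

**Compound list**

1 | 3-methylbut-2-enal | CC(C)=CC=O | starting material
2 | allenylboronic acid pinacol ester | C=C=CB1OC(C)(C)C(C)(C)O1 | starting material
3 | pinacol borate ester of 4 | C#CC[C@H](OB1OC(C)(C)C(C)(C)O1)C=C(C)C | intermediate
4 | (4S)-6-methylhept-5-en-1-yn-4-ol | C#CC[C@H](O)C=C(C)C | intermediate
5 | (E)-alkenyldimethylalane, aluminium alkoxide of 4 after methylalumination | C[Al](C)/C=C(C)/C[C@H](O[Al](C)C)C=C(C)C | intermediate
6 | (3E,6S)-4,8-dimethylnona-3,7-diene-1,6-diol | OCC/C=C(C)/C[C@H](O)C=C(C)C | intermediate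
7 | (4S,6E)-9-(tert-butyldimethylsilyloxy)-2,6-dimethylnona-2,6-dien-4-ol | CC(C)(C)[Si](C)(C)OCC/C=C(C)/C[C@H](O)C=C(C)C | intermediate
8 | potassium (1E,4S)-4-[2-(tert-butyldimethylsilyloxy)ethyl]-3,3,5-trimethylhexa-1,5-dien-1-olate | [K+].[O-]/C=C/C(C)(C)[C@@H](CCO[Si](C)(C)C(C)(C)C)C(C)=C | intermediate
9 | (4S)-4-[2-(tert-butyldimethylsilyloxy)ethyl]-3,3,5-trimethylhex-5-enal | O=CCC(C)(C)[C@@H](CCO[Si](C)(C)C(C)(C)C)C(C)=C | intermediate
10 | chloro(methyl)aluminium alkoxide of 11 | C[Al](Cl)OC1CC(=C)[C@H](CCO[Si](C)(C)C(C)(C)C)C(C)(C)C1 | intermediate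
11 | (4R)-4-[2-(tert-butyldimethylsilyloxy)ethyl]-5,5-dimethyl-3-methylidenecyclohexan-1-ol (C1 epimers) | OC1CC(=C)[C@H](CCO[Si](C)(C)C(C)(C)C)C(C)(C)C1 | intermediate
12 | (4R)-4-[2-(tert-butyldimethylsilyloxy)ethyl]-5,5-dimethyl-3-methylidenecyclohexan-1-one | O=C1CC(=C)[C@H](CCO[Si](C)(C)C(C)(C)C)C(C)(C)C1 | intermediate
13 | (4R)-4-(2-hydroxyethyl)-3,5,5-trimethylcyclohex-2-en-1-one | CC1=CC(=O)CC(C)(C)[C@H]1CCO | intermediate
14 | (4R)-4-(2-iodoethyl)-3,5,5-trimethylcyclohex-2-en-1-one | CC1=CC(=O)CC(C)(C)[C@H]1CCI | intermediate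
15 | propiolic acid | C#CC(=O)O | starting material
16 | (2E)-2,3-dibromoprop-2-enoic acid | OC(=O)/C(Br)=C\Br | intermediate
17 | (2E,4E,6E)-2,7-dimethylocta-2,4,6-trienedial | O=C/C(C)=C/C=C/C=C(C)/C=O | starting material
18 | (2E,4E,6E)-2,7-dimethylnona-2,4,6-trien-8-ynal | C#C/C(C)=C/C=C/C=C(C)/C=O | intermediate
19 | (2E,6E,8E,10E)-2-bromo-6,11-dimethyl-12-oxododeca-2,6,8,10-tetraen-4-ynoic acid | OC(=O)/C(Br)=C\C#C/C(C)=C/C=C/C=C(C)/C=O | intermediate
20 | (2E,4E,6E,8Z)-8-(4-bromo-5-oxofuran-2(5H)-ylidene)-2,7-dimethylocta-2,4,6-trienal | BrC1=C/C(=C/C(C)=C/C=C/C=C(C)/C=O)OC1=O | intermediate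
21 | iodo{2-[(1R)-2,6,6-trimethyl-4-oxocyclohex-2-en-1-yl]ethyl}zinc | CC1=CC(=O)CC(C)(C)[C@H]1CC[Zn]I | intermediate
22 | (2E,4E,6E,8Z)-2,7-dimethyl-8-[5-oxo-4-{2-[(1R)-2,6,6-trimethyl-4-oxocyclohex-2-en-1-yl]ethyl}furan-2(5H)-ylidene]octa-2,4,6-trienal | CC1=CC(=O)CC(C)(C)[C@H]1CCC1=C/C(=C/C(C)=C/C=C/C=C(C)/C=O)OC1=O | intermediate
23 | (4R,6R)-4-hydroxy-2,2,6-trimethylcyclohexan-1-one (actinol) | O=C1C(C)(C)C[C@H](O)C[C@H]1C | starting material
24 | (1R,5R)-3,3,5-trimethyl-4-oxocyclohexyl pivalate | O=C1C(C)(C)C[C@H](OC(=O)C(C)(C)C)C[C@H]1C | intermediate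
25 | (1R)-3,5,5-trimethyl-4-(trifluoromethanesulfonyloxy)cyclohex-3-en-1-yl pivalate | CC1=C(OS(=O)(=O)C(F)(F)F)C(C)(C)C[C@H](OC(=O)C(C)(C)C)C1 | intermediate
26 | (1R)-4-(hydroxymethyl)-3,5,5-trimethylcyclohex-3-en-1-yl pivalate | CC1=C(CO)C(C)(C)C[C@H](OC(=O)C(C)(C)C)C1 | intermediate
27 | (1R,4S,6R)-1-(hydroxymethyl)-2,2,6-trimethyl-7-oxabicyclo[4.1.0]heptan-4-yl pivalate | OC[C@@]12O[C@]1(C)C[C@@H](OC(=O)C(C)(C)C)CC2(C)C | intermediate
28 | (1S,4S,6R)-1-formyl-2,2,6-trimethyl-7-oxabicyclo[4.1.0]heptan-4-yl pivalate | O=C[C@@]12O[C@]1(C)C[C@@H](OC(=O)C(C)(C)C)CC2(C)C | intermediate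
29 | ethyl (2E)-4-(diethoxyphosphoryl)-3-methylbut-2-enoate | CCOC(=O)/C=C(C)/CP(=O)(OCC)OCC | starting material
30 | ethyl (2E,4E)-3-methyl-5-[(1S,4S,6R)-2,2,6-trimethyl-4-(pivaloyloxy)-7-oxabicyclo[4.1.0]heptan-1-yl]penta-2,4-dienoate | CCOC(=O)/C=C(C)/C=C/[C@@]12O[C@]1(C)C[C@@H](OC(=O)C(C)(C)C)CC2(C)C | intermediate
31 | (1S,4S,6R)-1-[(1E,3E)-5-hydroxy-3-methylpenta-1,3-dien-1-yl]-2,2,6-trimethyl-7-oxabicyclo[4.1.0]heptan-4-ol | OC/C=C(C)/C=C/[C@@]12O[C@]1(C)C[C@@H](O)CC2(C)C | intermediate
32 | {(2E,4E)-5-[(1S,4S,6R)-4-hydroxy-2,2,6-trimethyl-7-oxabicyclo[4.1.0]heptan-1-yl]-3-methylpenta-2,4-dien-1-yl}triphenylphosphonium bromide | [Br-].c1ccc(cc1)[P+](c1ccccc1)(c1ccccc1)C/C=C(C)/C=C/[C@@]12O[C@]1(C)C[C@@H](O)CC2(C)C | intermediate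
33 | phosphorus ylide of 32 | c1ccc(cc1)P(c1ccccc1)(c1ccccc1)=C/C=C(C)/C=C/[C@@]12O[C@]1(C)C[C@@H](O)CC2(C)C | intermediate
34 | 11'-cis isomer of 35 | CC1=CC(=O)CC(C)(C)[C@H]1CCC1=C/C(=C/C(C)=C/C=C/C=C(C)/C=C\C=C(C)\C=C\[C@@]23O[C@]2(C)C[C@@H](O)CC3(C)C)OC1=O | intermediate
35 | target, (5Z)-5-{(2E,4E,6E,8E,10E,12E)-13-[(1S,4S,6R)-4-hydroxy-2,2,6-trimethyl-7-oxabicyclo[4.1.0]heptan-1-yl]-2,7,11-trimethyltrideca-2,4,6,8,10,12-hexaen-1-ylidene}-3-{2-[(1R)-2,6,6-trimethyl-4-oxocyclohex-2-en-1-yl]ethyl}furan-2(5H)-one | CC1=CC(=O)CC(C)(C)[C@H]1CCC1=C/C(=C/C(C)=C/C=C/C=C(C)/C=C/C=C(C)/C=C/[C@@]23O[C@]2(C)C[C@@H](O)CC3(C)C)OC1=O | target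

**Step count and risks**

Total step count: 20. Longest linear sequence: 9 steps (steps 1–7, 11, 20; the epoxide branch, steps 12–19 and 20, is equally long).

Steps most likely to fail:

1. Step 5 (key step). Hydrogen may be transferred from C6–H instead of from the C5 methyl, or a cationic intermediate may be captured by chloride and eliminate unselectively; either would give the tetrasubstituted C5=C6 alkene and erase the C6 configuration. The fallback sets out from 9 and comes back at 13; it forms the same C3–C4 bond through an acylium ion instead of an ene process. Pinnick oxidation of 9 (NaClO2, NaH2PO4, 2-methylbut-2-ene) should give (4S)-4-[2-(tert-butyldimethylsilyloxy)ethyl]-3,3,5-trimethylhex-5-enoic acid F1. Oxalyl chloride with catalytic DMF converts it into the acid chloride F2. With SnCl4 in CH2Cl2 at −78 °C the isopropenyl methylene should attack the acylium ion and chloride should capture the tertiary cation, giving the β-chloro ketone F3. DBU then removes HCl by an E1cB path that can place the double bond only between C4 and C5, giving the silyl ether F4, and HCl in MeOH releases 13.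

2. Step 11. The organozinc may add to the aldehyde or to the ylidenebutenolide, the polyenal may decompose under the coupling conditions, or slow transmetalation may end in protodezincation. The fallback sets out from 14 and comes back at 22; it makes the C8–C9 bond on a small partner and builds the ylidene bond by aldol addition and elimination. The zinc reagent 21 from 14 is coupled (PdCl2(dppf)) with commercial 3-bromofuran-2(5H)-one (BrC1=CCOC1=O) to give 3-{2-[(1R)-2,6,6-trimethyl-4-oxocyclohex-2-en-1-yl]ethyl}furan-2(5H)-one F5. iPr3SiOTf and Et3N convert it into the 2-silyloxyfuran F6. A BF3·OEt2-promoted vinylogous Mukaiyama aldol addition to an excess of dialdehyde 17 at −78 °C should give the γ-(hydroxyalkyl)butenolide F7. MsCl with excess Et3N gives the mesylate F8, which eliminates in the same flask to 22; any (E)-ylidene isomer is equilibrated to the Z form with a trace of iodine.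

3. Step 10. The carboxylate may close in the 6-endo mode to a pyranone, the electron-poor polyenyne may oligomerise under palladium and copper catalysis, or the alkyne may homocouple. The fallback sets out from 17 and comes back at 20; it uses no alkyne. 3-Bromofuran-2(5H)-one is silylated (iPr3SiOTf, Et3N) to 3-bromo-2-(triisopropylsilyloxy)furan F9. Its vinylogous Mukaiyama aldol addition (BF3·OEt2, −78 °C) to excess 17 should give the hydroxyalkyl bromobutenolide F10. Mesylation to F11 and elimination with excess Et3N give 20.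

**Further compounds**

F1 | step 5 | (4S)-4-[2-(tert-butyldimethylsilyloxy)ethyl]-3,3,5-trimethylhex-5-enoic acid | OC(=O)CC(C)(C)[C@@H](CCO[Si](C)(C)C(C)(C)C)C(C)=C
F2 | step 5 | (4S)-4-[2-(tert-butyldimethylsilyloxy)ethyl]-3,3,5-trimethylhex-5-enoyl chloride | ClC(=O)CC(C)(C)[C@@H](CCO[Si](C)(C)C(C)(C)C)C(C)=C
F3 | step 5 | (4R)-3-chloro-4-[2-(tert-butyldimethylsilyloxy)ethyl]-3,5,5-trimethylcyclohexan-1-one (C3 epimers) | O=C1CC(C)(Cl)[C@H](CCO[Si](C)(C)C(C)(C)C)C(C)(C)C1
F4 | step 5 | (4R)-4-[2-(tert-butyldimethylsilyloxy)ethyl]-3,5,5-trimethylcyclohex-2-en-1-one | CC1=CC(=O)CC(C)(C)[C@H]1CCO[Si](C)(C)C(C)(C)C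
F5 | step 11 | 3-{2-[(1R)-2,6,6-trimethyl-4-oxocyclohex-2-en-1-yl]ethyl}furan-2(5H)-one | CC1=CC(=O)CC(C)(C)[C@H]1CCC1=CCOC1=O
F6 | step 11 | (4R)-3,5,5-trimethyl-4-{2-[2-(triisopropylsilyloxy)furan-3-yl]ethyl}cyclohex-2-en-1-one | CC1=CC(=O)CC(C)(C)[C@H]1CCc1ccoc1O[Si](C(C)C)(C(C)C)C(C)C
F7 | step 11 | (2E,4E,6E)-8-hydroxy-2,7-dimethyl-8-[5-oxo-4-{2-[(1R)-2,6,6-trimethyl-4-oxocyclohex-2-en-1-yl]ethyl}-2,5-dihydrofuran-2-yl]octa-2,4,6-trienal (diastereomers) | CC1=CC(=O)CC(C)(C)[C@H]1CCC1=CC(OC1=O)C(O)/C(C)=C/C=C/C=C(C)/C=O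
F8 | step 11 | methanesulfonate of F7 | CC1=CC(=O)CC(C)(C)[C@H]1CCC1=CC(OC1=O)C(OS(C)(=O)=O)/C(C)=C/C=C/C=C(C)/C=O
F9 | step 10 | 3-bromo-2-(triisopropylsilyloxy)furan | Brc1ccoc1O[Si](C(C)C)(C(C)C)C(C)C
F10 | step 10 | (2E,4E,6E)-8-(4-bromo-5-oxo-2,5-dihydrofuran-2-yl)-8-hydroxy-2,7-dimethylocta-2,4,6-trienal (diastereomers) | BrC1=CC(OC1=O)C(O)/C(C)=C/C=C/C=C(C)/C=O
F11 | step 10 | methanesulfonate of F10 | BrC1=CC(OC1=O)C(OS(C)(=O)=O)/C(C)=C/C=C/C=C(C)/C=O
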